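## Retrosynthetic overview

- Numbering: tetralin C1 (isopropyl), C4 (methyl), C4a, C5 to C8, C8a; pyrone O1', C2' (carbonyl), C3' (on C8), C4' (OH), C6' (styryl). The strategy rests on ring A: its contiguous C5–O, C6–O, C7–CHO triad is a 4-methoxyacetoacetyl unit, and C4a, C8a, C8 are the ketone carbon, the α-carbon and the α-acyl carbon of a 2-acyl p-menthanone (ring B).
- Last disconnections: cleavage of three methyl ethers, and reduction of a C7 thioester to the aldehyde.
- Key disconnection: ring A by a TiCl4-mediated formal [3+3] cyclocondensation (bonds C4a–C5 and C7–C8) of the ring-B 3-silyloxy enone carrying the pyronyl ketone with the 1,3-bis(silyloxy)diene of S-ethyl 4-methoxy-3-oxobutanethioate.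
- The silyloxy enone comes from aldol addition of the kinetic enolate of trans-carvomenthone (from (S)-carvone, which fixes C1 and C4) to yangonin-3-carbaldehyde, then oxidation and O-silylation.
- Ring order: the pyrone ring (4-hydroxy-6-methyl-2-pyrone) and ring B (carvone) are bought; ring A is formed last.

Key step: step 12

Remark: the target structure leaves the C8–C3' biaryl axis undefined; it is left uncontrolled, and the benzannulated compounds may appear as slowly interconverting rotamers.

## Route

Step 1
Reactants: 1 (S)-(+)-carvone
Product: 3 trans-carvomenthone, via cis-carvomenthone 2 (not isolated)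
Conditions: H2 (1 atm), 10% Pd/C, EtOAc, rt; filter; NaOMe (cat.), MeOH, rt
Reagents that add atoms: none
Why: Heterogeneous catalytic hydrogenation saturates both C=C bonds without touching the isopropyl-bearing carbon (future C1), and enolate epimerisation equilibrates the methyl-bearing carbon (future C4) to the diequatorial trans isomer under thermodynamic control.

Step 2
Reactants: 4 4-hydroxy-6-methyl-2H-pyran-2-one
Product: 5 4-methoxy-6-methyl-2H-pyran-2-one
Conditions: Me2SO4, K2CO3, acetone, reflux
Reagents that add atoms: dimethyl sulfate, COS(=O)(=O)OC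
Why: Williamson-type O-methylation of the acidic vinylogous acid, which for this pyrone should give mainly the 4-methoxy-2-pyrone.

Step 3
Reactants: 5 4-methoxy-6-methyl-2H-pyran-2-one; 6 4-methoxybenzaldehyde
Product: 7 yangonin
Conditions: Mg(OMe)2, MeOH, reflux
Reagents that add atoms: none
Why: Vinylogous aldol condensation of the magnesium dienolate of the 6-methyl group with a non-enolisable aldehyde, the E alkene resulting from thermodynamically controlled elimination.

Step 4
Reactants: 7 yangonin
Product: 9 yangonin-3-carbaldehyde, via iminium chloride 8 (not isolated)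
Conditions: POCl3, DMF, 0 to 60 °C; aq NaOAc
Reagents that add atoms: N,N-dimethylformamide, CN(C)C=O; water, O
Why: Vilsmeier–Haack formylation at C3, the terminus of the donor chain (4-OMe, ring oxygen, anisyl through the styryl unit) and the usual site of electrophilic substitution in 4-methoxy-2-pyrones, followed by hydrolysis of the iminium salt.

Step 5
Reactants: 3 trans-carvomenthone; 9 yangonin-3-carbaldehyde
Product: 11 aldol adduct, via lithium enolate 10 (not isolated)
Conditions: LiN(iPr)2, THF, −78 °C; then 9 in THF, −78 °C; AcOH quench at −78 °C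
Reagents that add atoms: none
Why: Kinetic deprotonation at the CH2 α-carbon gives the less substituted lithium enolate, whose aldol addition to the aldehyde outruns conjugate attack on the pyrone; the two new centres (future C8a and C8) form as a mixture and are erased in steps 6 and 7.

Step 6
Reactants: 11 aldol adduct
Product: 12 1,3-diketone
Conditions: Dess–Martin periodinane, NaHCO3, CH2Cl2, 0 °C to rt
Reagents that add atoms: none
Why: Dess–Martin oxidation of a β-hydroxy ketone under buffered conditions avoids dehydration and retro-aldol cleavage, and the epimerisable α-carbons rest in the all-equatorial arrangement (methyl trans to isopropyl).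

Step 7
Reactants: 12 1,3-diketone
Product: 13 ring-B 3-silyloxy enone
Conditions: Me3SiOTf, Et3N, CH2Cl2, 0 °C; non-aqueous work-up, used crude
Reagents that add atoms: trimethylsilyl trifluoromethanesulfonate, C[Si](C)(C)OS(=O)(=O)C(F)(F)F
Why: Soft enolisation and O-silylation at the most acidic C–H (C8a, between the carbonyls) gives the 3-silyloxy-2-en-1-one with an endocyclic C4a=C8a bond and leaves C4–H untouched; an exocyclic O-silyl isomer would lead to the same titanium chelate in step 12.

Step 8
Reactants: 14 Meldrum's acid; 15 methoxyacetyl chloride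
Product: 16 acyl Meldrum's acid
Conditions: pyridine, CH2Cl2, 0 °C to rt
Reagents that add atoms: none
Why: C-acylation of the highly acidic Meldrum's acid with an acid chloride (Oikawa–Yonemitsu acylation).

Step 9
Reactants: 16 acyl Meldrum's acid
Product: 17 S-ethyl 4-methoxy-3-oxobutanethioate
Conditions: EtSH, toluene, 80 °C, sealed tube
Reagents that add atoms: ethanethiol, CCS
Why: Thermolysis of the acyl Meldrum's acid releases an acylketene with loss of acetone and CO2, and the thiol traps it as the β-keto thioester.

Step 10
Reactants: 17 S-ethyl 4-methoxy-3-oxobutanethioate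
Product: 18 mono(silyl enol ether)
Conditions: Me3SiCl, Et3N, toluene, rt
Reagents that add atoms: chlorotrimethylsilane, C[Si](C)(C)Cl
Why: O-silylation of the enolised β-keto thioester gives the 3-silyloxy enethioate, the standard first stage of Chan-type diene preparation.

Step 11
Reactants: 18 mono(silyl enol ether)
Product: 20 1,3-bis(silyloxy)diene, via lithium dienolate 19 (not isolated)
Conditions: LiN(iPr)2, THF, −78 °C; Me3SiCl, −78 to 0 °C; non-aqueous work-up
Reagents that add atoms: chlorotrimethylsilane, C[Si](C)(C)Cl
Why: γ-Deprotonation of the vinylogous thioester and O-silylation of the dienolate give the silyl ketene O,S-acetal diene, whose double-bond geometry is irrelevant for the benzannulation.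

Step 12
Reactants: 13 ring-B 3-silyloxy enone; 20 1,3-bis(silyloxy)diene
Product: 22 ring A salicylate thioester, via conjugate adduct 21 (not isolated)
Conditions: TiCl4 (1.1 equiv), CH2Cl2, −78 °C, 13 premixed with TiCl4; then 20 (1.5 equiv), −78 to 20 °C; aq HCl
Reagents that add atoms: none
Why: TiCl4 exchanges the ring O–SiMe3 of 13 for O–TiCl3 and chelates the C8 carbonyl, the methoxy-bearing terminal carbon of 20 adds to C4a with loss of the C4a oxygen (C4a–C5, adduct 21), and the remaining silyl ketene O,S-acetal carbon attacks the titanium-bound C8 carbonyl (C7–C8), after which loss of the C8 oxygen and enolisation of the C6 ketone aromatise ring A. The closest known reaction is the TiCl4-mediated formal [3+3] cyclocondensation of 1,3-bis(silyloxy)-1,3-dienes with 3-silyloxy-2-en-1-ones to salicylates (Chan-type diene benzannulation), which tolerates 4-alkoxy dienes and enones derived from 2-acylcyclohexanones. Ring A closes by an intramolecular Mukaiyama aldol addition, 6-exo-trig at the C8 carbonyl, followed by dehydration. No stereocentre is formed: C1 and C4 come unchanged from 3, the trans arrangement lets both benzylic groups sit pseudoaxial beside the new peri substituents, and the C8–C3' axis is not controlled. The pairing C5 to C4a and C7 to C8 is needed and should follow from the unhindered terminal carbon reacting first at the former silyloxy carbon, while C8 is screened on both faces by the 2'-carbonyl and 4'-methoxy groups of the twisted pyrone. Attack at C4a must also beat attack at C4' of the pyrone, whose MeO–C4'=C3'–C8=O unit is a second β-alkoxy enone; only the ring enol ether can undergo silicon-to-titanium exchange, and the resulting six-membered chelate holds C8=O in the plane of C4a=C8a and forces the pyrone out of conjugation, which is why 13 is premixed with TiCl4 before 20 is added.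

Step 13
Reactants: 22 ring A salicylate thioester
Product: 23 tri-O-methyl heimiomycin A
Conditions: Et3SiH, Pd/CaCO3 poisoned with Pb(OAc)2 (Lindlar catalyst), acetone, rt
Reagents that add atoms: none
Why: Fukuyama reduction, in which zerovalent palladium inserts into the acyl–sulfur bond and the silane delivers hydride, gives the C7 aldehyde without touching the pyrone lactone, and the poisoned catalyst should spare the styryl alkene.

Step 14
Reactants: 23 tri-O-methyl heimiomycin A
Product: 24 heimiomycin A
Conditions: BBr3, CH2Cl2, −78 to 0 °C; then MeOH, H2O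
Reagents that add atoms: none
Why: Lewis acid-mediated demethylation (bromide attack on boron-activated O-methyl groups) cleaves the two aryl methyl ethers and the vinylogous methyl ester of the pyrone, while the aldehyde is held as a boron chelate with the neighbouring phenol until hydrolysis.

## Compound list

1 | (S)-(+)-carvone | CC(=C)[C@H]1CC=C(C)C(=O)C1 | starting material
2 | cis-carvomenthone, (2R,5S)-2-methyl-5-(propan-2-yl)cyclohexan-1-one | CC(C)[C@H]1CC[C@@H](C)C(=O)C1 | intermediate
3 | trans-carvomenthone, (2S,5S)-2-methyl-5-(propan-2-yl)cyclohexan-1-one | CC(C)[C@H]1CC[C@H](C)C(=O)C1 | intermediate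
4 | 4-hydroxy-6-methyl-2H-pyran-2-one | Cc1cc(O)cc(=O)o1 | starting material
5 | 4-methoxy-6-methyl-2H-pyran-2-one | COc1cc(C)oc(=O)c1 | intermediate
6 | 4-methoxybenzaldehyde | COc1ccc(C=O)cc1 | starting material
7 | yangonin, 4-methoxy-6-[(E)-2-(4-methoxyphenyl)ethenyl]-2H-pyran-2-one | COc1ccc(/C=C/c2cc(OC)cc(=O)o2)cc1 | intermediate
8 | C3 dimethyliminium chloride of yangonin (Vilsmeier adduct) | COc1ccc(/C=C/c2cc(OC)c(C=[N+](C)C)c(=O)o2)cc1.[Cl-] | intermediate
9 | yangonin-3-carbaldehyde, 4-methoxy-6-[(E)-2-(4-methoxyphenyl)ethenyl]-2-oxo-2H-pyran-3-carbaldehyde | COc1ccc(/C=C/c2cc(OC)c(C=O)c(=O)o2)cc1 | intermediate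
10 | kinetic lithium enolate of trans-carvomenthone (enolate C=C toward the CH2 α-carbon) | CC(C)[C@H]1CC[C@H](C)C(O[Li])=C1 | intermediate
11 | aldol adduct: trans-carvomenthone bearing a hydroxy(4-methoxy-6-styryl-2-oxopyran-3-yl)methyl group on the former CH2 α-carbon; mixture at the two new centres | CC(C)[C@H]1CC[C@H](C)C(=O)C1C(O)c1c(OC)cc(/C=C/c2ccc(OC)cc2)oc1=O | intermediate
12 | 1,3-diketone: 2-(pyrone-3-carbonyl) derivative of trans-carvomenthone, drawn as the all-equatorial keto form (acyl trans to isopropyl, methyl trans to isopropyl) | CC(C)[C@H]1CC[C@H](C)C(=O)[C@@H]1C(=O)c1c(OC)cc(/C=C/c2ccc(OC)cc2)oc1=O | intermediate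
13 | ring-B 3-silyloxy enone: trimethylsilyl enol ether (C4a=C8a) with the exocyclic pyronyl ketone at C8; isopropyl and methyl trans | CC(C)[C@H]1CC[C@H](C)C(O[Si](C)(C)C)=C1C(=O)c1c(OC)cc(/C=C/c2ccc(OC)cc2)oc1=O | intermediate
14 | Meldrum's acid | CC1(C)OC(=O)CC(=O)O1 | starting material
15 | methoxyacetyl chloride | COCC(Cl)=O | starting material
16 | 5-(1-hydroxy-2-methoxyethylidene)-2,2-dimethyl-1,3-dioxane-4,6-dione | COCC(O)=C1C(=O)OC(C)(C)OC1=O | intermediate
17 | S-ethyl 4-methoxy-3-oxobutanethioate | CCSC(=O)CC(=O)COC | intermediate
18 | S-ethyl (Z)-4-methoxy-3-(trimethylsilyloxy)but-2-enethioate (geometry not critical) | CCSC(=O)/C=C(\O[Si](C)(C)C)COC | intermediate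
19 | lithium dienolate of 18 (γ-deprotonated) | CO/C=C(\O[Si](C)(C)C)/C=C(/O[Li])SCC | intermediate
20 | 1-ethylsulfanyl-4-methoxy-1,3-bis(trimethylsilyloxy)buta-1,3-diene (geometry not critical) | CO/C=C(\O[Si](C)(C)C)/C=C(/O[Si](C)(C)C)SCC | intermediate
21 | conjugate adduct: C4a carries the CH(OMe)C(=O)CH2C(=O)SEt chain, C4a=C8a retained, C8 ketone free; mixture at the CH(OMe) centre | CC(C)[C@H]1CC[C@H](C)C(C(OC)C(=O)CC(=O)SCC)=C1C(=O)c1c(OC)cc(/C=C/c2ccc(OC)cc2)oc1=O | intermediate
22 | ring A salicylate thioester: (1R,4S)-tetralin with C5 OMe, C6 OH, C7 C(=O)SEt, C8 4-methoxy-6-(4-methoxystyryl)-2-oxopyran-3-yl | CC(C)[C@H]1CC[C@H](C)c2c(OC)c(O)c(C(=O)SCC)c(-c3c(OC)cc(/C=C/c4ccc(OC)cc4)oc3=O)c21 | intermediate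
23 | tri-O-methyl heimiomycin A: (1R,4S)-tetralin with C5 OMe, C6 OH, C7 CHO, C8 dimethylated styrylpyrone | CC(C)[C@H]1CC[C@H](C)c2c(OC)c(O)c(C=O)c(-c3c(OC)cc(/C=C/c4ccc(OC)cc4)oc3=O)c21 | intermediate
24 | heimiomycin A | CC(C)[C@H]1CC[C@H](C)c2c(O)c(O)c(C=O)c(-c3c(O)cc(/C=C/c4ccc(O)cc4)oc3=O)c21 | target

## Step count and risks

Total steps: 14. Longest linear sequence: 9 steps (steps 2, 3, 4, 5, 6, 7, 12, 13, 14, from 4-hydroxy-6-methyl-2-pyrone).

Steps most likely to fail:

Step 12. The diene may add to C4' of the pyrone with displacement of methoxide instead of to C4a, or the open-chain adduct may fail to close onto the screened, vinylogous-ester-like C8 carbonyl and hydrolyse on work-up. Fallback, setting out from 11 and coming back at 22: the two bonds are made in separate operations, the first while C8 is still a protected carbinol so that the pyrone has no acyl activation. Silylation of 11 (Et3SiOTf, 2,6-lutidine, CH2Cl2, −78 °C) gives the triethylsilyl ether F1. A TiCl4-mediated vinylogous Mukaiyama aldol addition of 20 through its terminal carbon to the ring ketone, now the only activated electrophile, gives the tertiary alcohol F2 (C4a–C5 bond). HF·pyridine in THF removes the silyl group to give the diol F3, and Dess–Martin oxidation of its secondary carbinol gives the β-hydroxy triketone thioester F4. Intramolecular Knoevenagel condensation of the β-keto thioester methylene with the C8 ketone (TiCl4, pyridine, THF; Lehnert conditions), then acid-mediated loss of the tertiary C4a hydroxyl and tautomerisation (TsOH, toluene), closes and aromatises ring A to 22.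

Step 13. Palladium hydride formed from the silane may saturate the styryl alkene, and insertion into the doubly ortho-substituted thioester may be slow. Fallback, setting out from 22 and coming back at 23: NaBH4 (EtOH/THF, 0 °C) reduces the thioester, but not the vinylogous-carbonate lactone or the alkene, to the salicyl alcohol F5, and MnO2 (CH2Cl2, rt) oxidises the benzylic alcohol to 23.

Step 4. The chloroiminium ion may be too weak an electrophile for the lactone-deactivated enol ether, or may attack C5 of the pyrone or the styryl alkene. Fallback, setting out from 5 and coming back at 9: the C3 substituent is placed as a halogen before the styryl group exists. NBS (MeCN, rt) brominates 5 at C3 to the bromopyrone F6, the Mg(OMe)2 condensation with 6 gives 3-bromoyangonin F7, and bromine–magnesium exchange (i-PrMgCl·LiCl, THF, −40 °C) followed by DMF and mild acidic work-up gives 9.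

## Further compounds

F1 | step 12 | triethylsilyl ether of aldol adduct 11 | CC(C)[C@H]1CC[C@H](C)C(=O)C1C(O[Si](CC)(CC)CC)c1c(OC)cc(/C=C/c2ccc(OC)cc2)oc1=O
F2 | step 12 | tertiary alcohol from addition of the diene terminal carbon to the ring ketone of F1 (δ-hydroxy β-keto thioester, diastereomer mixture) | CC(C)[C@H]1CC[C@H](C)C(O)(C(OC)C(=O)CC(=O)SCC)C1C(O[Si](CC)(CC)CC)c1c(OC)cc(/C=C/c2ccc(OC)cc2)oc1=O
F3 | step 12 | diol from desilylation of F2 | CC(C)[C@H]1CC[C@H](C)C(O)(C(OC)C(=O)CC(=O)SCC)C1C(O)c1c(OC)cc(/C=C/c2ccc(OC)cc2)oc1=O
F4 | step 12 | β-hydroxy triketone thioester (C8 ketone, tertiary C4a hydroxyl) | CC(C)[C@H]1CC[C@H](C)C(O)(C(OC)C(=O)CC(=O)SCC)C1C(=O)c1c(OC)cc(/C=C/c2ccc(OC)cc2)oc1=O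
F5 | step 13 | salicyl alcohol: (1R,4S)-tetralin with C5 OMe, C6 OH, C7 CH2OH, C8 dimethylated styrylpyrone | CC(C)[C@H]1CC[C@H](C)c2c(OC)c(O)c(CO)c(-c3c(OC)cc(/C=C/c4ccc(OC)cc4)oc3=O)c21
F6 | step 4 | 3-bromo-4-methoxy-6-methyl-2H-pyran-2-one | COc1cc(C)oc(=O)c1Br
F7 | step 4 | 3-bromoyangonin, 3-bromo-4-methoxy-6-[(E)-2-(4-methoxyphenyl)ethenyl]-2H-pyran-2-one | COc1ccc(/C=C/c2cc(OC)c(Br)c(=O)o2)cc1
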